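**Plan**
- Retrosynthesis: the depside ester bond O4'–C(=O) is cut first, giving a ring A acid chloride and a ring B enol. With ring B taken down to the cyclohexane-2,4-dione level, C2'–C3' (Claisen) and C1'–C6' (Michael) are cut next.
- Enabling feature: in ring B the carboxyl carbon on C1' lies between the oxygenated C2' and the pentyl-bearing C6', and O2' and O4' are 1,3-related. Carboxyl–C1'–C2' is therefore a malonate, and C3'–C4'(O)–C5'–C6'(pentyl) is non-3-en-2-one.
- Forward: the ring A acid chloride is made from 3,5-dimethoxybenzaldehyde (steps 1–7). The ring B carbocycle, the only ring formed in the route, closes in step 8. O4' is acylated (step 9), ring B is aromatized through a C1' selenoxide (step 10), and both benzyl groups are removed (step 11).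
- Stereochemistry: the target has no stereocentre. C1' and C6' of the dione (racemic, trans by epimerisation at C1') and the transient C1' selenide centre are erased on aromatization.

Key step: step 8

Assumption: 14 and 15 are written as keto tautomers, although 14 should be largely enolised across C2'–C3'–C4'. All sp3 centres of ring B are racemic and only relative configuration is meant. Primed locants are those of ring B in the target.

**Step 1**
Reactants: 1 3,5-dimethoxybenzaldehyde
Product: 2 1,3-dimethoxy-5-(prop-1-en-1-yl)benzene
Conditions: EtPPh3Br, KOtBu, THF, 0 °C → rt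
Reagents that add atoms: ethyltriphenylphosphonium bromide, CC[P+](c1ccccc1)(c1ccccc1)c1ccccc1.[Br-]
Why: Wittig olefination of an aromatic aldehyde by a non-stabilised ylide is reliable, and the E/Z mixture expected is of no consequence because the double bond is hydrogenated next.

**Step 2**
Reactants: 2 1,3-dimethoxy-5-(prop-1-en-1-yl)benzene
Product: 3 1,3-dimethoxy-5-propylbenzene
Conditions: H2 (1 atm), 10% Pd/C, EtOAc, rt
Reagents that add atoms: none
Why: Catalytic hydrogenation of a styrene-type alkene over Pd/C is routine and leaves aryl methyl ethers untouched.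

**Step 3**
Reactants: 3 1,3-dimethoxy-5-propylbenzene
Product: 5 2,4-dimethoxy-6-propylbenzaldehyde, via iminium chloride 4 (not isolated)
Conditions: POCl3, DMF, 0 °C → 70 °C; then ice-water, rt
Reagents that add atoms: N,N-dimethylformamide, CN(C)C=O; water, O
Why: Vilsmeier–Haack formylation of this electron-rich arene should occur para to one methoxy group and ortho to the other, the position between the two methoxy groups being the more hindered, as is general for 5-alkylresorcinol dimethyl ethers.

**Step 4**
Reactants: 5 2,4-dimethoxy-6-propylbenzaldehyde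
Product: 7 2-hydroxy-4-methoxy-6-propylbenzaldehyde, via dichloroboron chelate 6 (not isolated)
Conditions: BCl3 (1.2 equiv), CH2Cl2, −78 °C → 0 °C; then H2O
Reagents that add atoms: none
Why: BCl3 bridges the formyl oxygen and the ortho methoxy oxygen and so cleaves only that methyl ether (chelation-controlled Lewis acid demethylation), leaving the para methoxy group in place.

**Step 5**
Reactants: 7 2-hydroxy-4-methoxy-6-propylbenzaldehyde
Product: 8 2-(benzyloxy)-4-methoxy-6-propylbenzaldehyde
Conditions: BnBr, K2CO3, DMF, 60 °C
Reagents that add atoms: benzyl bromide, BrCc1ccccc1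
Why: Williamson etherification of the phenoxide masks the ring A phenol as a benzyl ether, which is removed together with the benzyl ester in the last step.

**Step 6**
Reactants: 8 2-(benzyloxy)-4-methoxy-6-propylbenzaldehyde
Product: 9 2-(benzyloxy)-4-methoxy-6-propylbenzoic acid
Conditions: NaClO2, NaH2PO4, 2-methylbut-2-ene, t-BuOH/H2O, rt
Reagents that add atoms: sodium chlorite, [Na+].[O-]Cl=O
Why: Pinnick oxidation takes the hindered aryl aldehyde to the acid under buffered conditions, 2-methylbut-2-ene trapping HOCl so that the electron-rich ring is not chlorinated and the benzyl ether is untouched.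

**Step 7**
Reactants: 9 2-(benzyloxy)-4-methoxy-6-propylbenzoic acid
Product: 10 2-(benzyloxy)-4-methoxy-6-propylbenzoyl chloride
Conditions: (COCl)2, cat. DMF, CH2Cl2, 0 °C → rt; volatiles removed, used crude
Reagents that add atoms: oxalyl chloride, ClC(=O)C(Cl)=O
Why: Acid chloride formation through the catalytic chloroiminium species is mild enough for the benzyl ether and gives an acylating agent reactive enough for a 2,6-disubstituted benzoyl group.

**Step 8**
Reactants: 11 dibenzyl malonate; 12 (E)-non-3-en-2-one
Product: 14 benzyl trans-2,4-dioxo-6-pentylcyclohexane-1-carboxylate, via Michael adduct 13 (not isolated)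
Conditions: NaH (1.05 equiv), cat. BnOH, THF, 0 °C; add 12, rt → 65 °C; then 1 M HCl, 0 °C
Reagents that add atoms: none
Why: The sodium enolate of 11 adds in conjugate fashion to C4 of 12 (Michael addition, forging C1'–C6'); proton transfer through the catalytic benzyl alcohol relays the charge to the methyl-ketone enolate of 13, which attacks one benzyl ester carbonyl (Dieckmann-type Claisen condensation, forging C2'–C3') with loss of benzyloxide, and this base at once deprotonates the vinylogous acid formed and so pulls every earlier equilibrium forward. The closest known reaction type is the malonate–enone Michael–Dieckmann annulation that delivers alkyl dihydroresorcylates. The single ring closes in the 6-(enolendo)-exo-trig mode. C6' is created in the Michael addition without control (racemic), and C1', the α-carbon of a β-keto ester, should epimerise through its enol to the trans isomer with pentyl and ester both equatorial; neither centre survives step 10. The step needs 1,4- rather than 1,2-addition, which the stabilised malonate anion secures because its 1,2-adduct reverts, and closure through the methyl rather than the C5' methylene enolate, which ring size secures since attack from C5' would lead to a strained cyclobutanone.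

**Step 9**
Reactants: 14 benzyl trans-2,4-dioxo-6-pentylcyclohexane-1-carboxylate; 10 2-(benzyloxy)-4-methoxy-6-propylbenzoyl chloride
Product: 15 benzyl trans-4-{[2-(benzyloxy)-4-methoxy-6-propylbenzoyl]oxy}-2-oxo-6-pentylcyclohex-3-ene-1-carboxylate
Conditions: Et3N (1.2 equiv), CH2Cl2, 0 °C → rt
Reagents that add atoms: none
Why: O-acylation of a cyclic 1,3-dione enolate by an aroyl chloride (enol ester formation) is standard; the bulky 2,6-disubstituted acyl group should go to the unencumbered O4' and not to O2' beside the C1' ester, and with no DMAP or cyanide present the acyl group should not migrate to C3'; no stereocentre is touched.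

**Step 10**
Reactants: 15 benzyl trans-4-{[2-(benzyloxy)-4-methoxy-6-propylbenzoyl]oxy}-2-oxo-6-pentylcyclohex-3-ene-1-carboxylate
Product: 19 benzyl 4-{[2-(benzyloxy)-4-methoxy-6-propylbenzoyl]oxy}-2-hydroxy-6-pentylbenzoate, via C1' selenide 16 (not isolated), via selenoxide 17 (not isolated), via dienone 18 (not isolated)
Conditions: PhSeCl (1.1 equiv), pyridine, CH2Cl2, 0 °C; 1 M HCl wash; then 30% aq H2O2 (2.2 equiv), CH2Cl2, 0 °C → rt
Reagents that add atoms: none
Why: α-Selenenylation of the β-keto ester enol at C1' by the PhSeCl–pyridine complex should occur anti to the pseudoaxial pentyl group on C6', placing selenium cis to H6', so that after oxidation the selenoxide undergoes syn elimination toward its only β-hydrogen and the resulting 4H-dienone tautomerises to the hydrogen-bonded phenol (selenoxide elimination–aromatization); the excess peroxide takes the expelled benzeneselenenic acid on to the seleninic acid, and all stereocentres of ring B disappear.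

**Step 11**
Reactants: 19 benzyl 4-{[2-(benzyloxy)-4-methoxy-6-propylbenzoyl]oxy}-2-hydroxy-6-pentylbenzoate
Product: 20 stenosporic acid
Conditions: H2 (1 atm), 10% Pd/C, EtOAc, rt
Reagents that add atoms: none
Why: Hydrogenolysis over Pd/C cleaves the benzyl ether and the benzyl ester in one operation under neutral conditions that leave the depside ester, the methyl ether and both arenes intact.

**Compound list**
1 | 3,5-dimethoxybenzaldehyde | COc1cc(C=O)cc(OC)c1 | starting material
2 | 1,3-dimethoxy-5-(prop-1-en-1-yl)benzene (E/Z mixture) | CC=Cc1cc(OC)cc(OC)c1 | intermediate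
3 | 1,3-dimethoxy-5-propylbenzene | CCCc1cc(OC)cc(OC)c1 | intermediate
4 | [(2,4-dimethoxy-6-propylphenyl)methylidene]dimethyliminium chloride (not isolated) | CCCc1cc(OC)cc(OC)c1C=[N+](C)C.[Cl-] | intermediate
5 | 2,4-dimethoxy-6-propylbenzaldehyde | CCCc1cc(OC)cc(OC)c1C=O | intermediate
6 | 2-[(dichloroboranyl)oxy]-4-methoxy-6-propylbenzaldehyde, boron chelated to the formyl oxygen (not isolated) | CCCc1cc(OC)cc(OB(Cl)Cl)c1C=O | intermediate
7 | 2-hydroxy-4-methoxy-6-propylbenzaldehyde | CCCc1cc(OC)cc(O)c1C=O | intermediate
8 | 2-(benzyloxy)-4-methoxy-6-propylbenzaldehyde | CCCc1cc(OC)cc(OCc2ccccc2)c1C=O | intermediate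
9 | 2-(benzyloxy)-4-methoxy-6-propylbenzoic acid | CCCc1cc(OC)cc(OCc2ccccc2)c1C(=O)O | intermediate
10 | 2-(benzyloxy)-4-methoxy-6-propylbenzoyl chloride | CCCc1cc(OC)cc(OCc2ccccc2)c1C(=O)Cl | intermediate
11 | dibenzyl malonate | O=C(CC(=O)OCc1ccccc1)OCc1ccccc1 | starting material
12 | (E)-non-3-en-2-one | CCCCC/C=C/C(C)=O | starting material
13 | dibenzyl 2-(2-oxononan-4-yl)propanedioate (racemic, not isolated) | CCCCCC(CC(C)=O)C(C(=O)OCc1ccccc1)C(=O)OCc1ccccc1 | intermediate
14 | benzyl trans-2,4-dioxo-6-pentylcyclohexane-1-carboxylate (racemic, relative configuration drawn) | CCCCC[C@@H]1CC(=O)CC(=O)[C@H]1C(=O)OCc1ccccc1 | intermediate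
15 | benzyl trans-4-{[2-(benzyloxy)-4-methoxy-6-propylbenzoyl]oxy}-2-oxo-6-pentylcyclohex-3-ene-1-carboxylate (racemic) | CCCCC[C@@H]1CC(OC(=O)c2c(OCc3ccccc3)cc(OC)cc2CCC)=CC(=O)[C@H]1C(=O)OCc1ccccc1 | intermediate
16 | benzyl 4-{[2-(benzyloxy)-4-methoxy-6-propylbenzoyl]oxy}-2-oxo-6-pentyl-1-(phenylselanyl)cyclohex-3-ene-1-carboxylate, selenium trans to pentyl and cis to H6' (racemic, not isolated) | CCCCC[C@@H]1CC(OC(=O)c2c(OCc3ccccc3)cc(OC)cc2CCC)=CC(=O)[C@]1([Se]c4ccccc4)C(=O)OCc5ccccc5 | intermediate
17 | the Se-oxide of 16, both configurations at selenium (not isolated) | CCCCC[C@@H]1CC(OC(=O)c2c(OCc3ccccc3)cc(OC)cc2CCC)=CC(=O)[C@]1([Se](=O)c4ccccc4)C(=O)OCc5ccccc5 | intermediate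
18 | benzyl 4-{[2-(benzyloxy)-4-methoxy-6-propylbenzoyl]oxy}-6-oxo-2-pentylcyclohexa-1,4-diene-1-carboxylate (not isolated) | CCCCCC1=C(C(=O)OCc2ccccc2)C(=O)C=C(OC(=O)c2c(OCc3ccccc3)cc(OC)cc2CCC)C1 | intermediate
19 | benzyl 4-{[2-(benzyloxy)-4-methoxy-6-propylbenzoyl]oxy}-2-hydroxy-6-pentylbenzoate | CCCCCc1cc(OC(=O)c2c(OCc3ccccc3)cc(OC)cc2CCC)cc(O)c1C(=O)OCc1ccccc1 | intermediate
20 | stenosporic acid, 4-[(2-hydroxy-4-methoxy-6-propylbenzoyl)oxy]-2-hydroxy-6-pentylbenzoic acid | CCCCCc1cc(OC(=O)c2c(O)cc(OC)cc2CCC)cc(O)c1C(=O)O | target

**Step count and risks**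

Total steps: 11. Longest linear sequence: 10 steps (steps 1–7, 9, 10, 11, from 3,5-dimethoxybenzaldehyde); the ring B branch runs through steps 8–11.

Steps most likely to fail:

1. Step 9. The acyl group may be delivered to O2' or to C3' instead of O4', or may migrate from oxygen to C3' once the enol ester has formed. The fallback reverses the order of acylation and aromatization and sets out from 14. Bromine (1 equiv) in DMF at 0 °C should brominate C3' to give benzyl 3-bromo-2,4-dioxo-6-pentylcyclohexane-1-carboxylate F1, which is not isolated. On warming to 80 °C it should lose HBr by 1,4-elimination across its bis-enol to give benzyl 2,4-dihydroxy-6-pentylbenzoate F2. Acylation of F2 with 10 (pyridine, CH2Cl2, 0 °C → rt) should then take place at the free 4-hydroxyl, the 2-hydroxyl being held in a hydrogen bond to the ester carbonyl. The route is rejoined at 19, and steps 9 and 10 are bypassed.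

2. Step 10. Selenium may be delivered to the face cis to the pentyl group, leaving the selenoxide without a syn β-hydrogen, or the peroxide may attack the vinylogous anhydride and strip the aroyl group. The fallback is a catalytic dehydrogenation that needs neither selenium nor peroxide and has no facial requirement. It sets out from 15 and uses Pd(O2CCF3)2 (5 mol%), 2-(dimethylamino)pyridine, TsOH and O2 (1 atm) in DMSO at 80 °C, the known divalent-palladium aerobic dehydrogenation of cyclohexenones to phenols. A palladium enolate at C1' undergoes β-hydride elimination toward C6' and the dienone tautomerises. The route is rejoined at 19, and no compound outside the list is made (entry F0).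

3. Step 8. Benzyloxide may consume the benzyl esters, or the Michael adduct may revert or oligomerise before the Claisen closure takes place. The fallback changes the ester and sets out from 12 with commercial dimethyl malonate (COC(=O)CC(=O)OC) under NaOMe in MeOH at reflux. This passes through dimethyl 2-(2-oxononan-4-yl)propanedioate F3, not isolated, to methyl trans-2,4-dioxo-6-pentylcyclohexane-1-carboxylate F4. The β-keto ester of F4 is then exchanged with benzyl alcohol (cat. DMAP, toluene, reflux, 4 Å sieves to take up methanol). The route is rejoined at 14.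

**Further compounds**
F1 | step 9 | benzyl 3-bromo-2,4-dioxo-6-pentylcyclohexane-1-carboxylate (not isolated, C3' configuration undefined) | CCCCC[C@@H]1CC(=O)C(Br)C(=O)[C@H]1C(=O)OCc1ccccc1
F2 | step 9 | benzyl 2,4-dihydroxy-6-pentylbenzoate | CCCCCc1cc(O)cc(O)c1C(=O)OCc1ccccc1
F0 | step 10 | none | none
F3 | step 8 | dimethyl 2-(2-oxononan-4-yl)propanedioate (racemic, not isolated) | CCCCCC(CC(C)=O)C(C(=O)OC)C(=O)OC
F4 | step 8 | methyl trans-2,4-dioxo-6-pentylcyclohexane-1-carboxylate (racemic) | CCCCC[C@@H]1CC(=O)CC(=O)[C@H]1C(=O)OC
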